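**Retrosynthetic overview**

1. Feature: the central hexasubstituted benzene, ring A (C1 2-(3-methoxyphenyl)ethyl; C2, C4, C6 4-hydroxybenzyl; C3 OH; C5 OMe). Its C3–C6 segment, with oxygen on C3 and C5 and benzyl groups on C4 and C6, is the diene of a 3,5-dibenzyl-4,6-dimethoxy-2-pyrone; C1–C2 is an alkyne whose aroyl group is a masked C2 benzyl.
2. Last operations: the C2 CH2 from the C2 diaryl ketone by ionic hydrogenation; before that, the C3 OH (ketone-directed demethylation) and the three ArOH (debenzylation) in one BCl3 step.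
3. Key disconnection: ring A from the pyrone and a 1-arylpent-2-yn-1-one by Diels–Alder addition (bonds C6–C1 and C2–C3) and loss of CO2.
4. Pyrone from dimethyl 3-oxopentanedioate and 4-(benzyloxy)benzyl chloride (two C-benzylations, O-methylation, half-hydrolysis, ketene ring closure); ynone from 3-methoxybenzyl chloride, propargyl Grignard reagent and 4-(benzyloxy)benzoyl chloride.
5. Ring order: pyrone ring (step 4), then ring A (step 7); the outer benzene rings are bought.

Key step: step 7

Remark: the keto diester, enol ether, half-acid and acid chloride stages are racemic, diastereomeric or E/Z mixtures. All these elements vanish when the pyrone forms, so those compounds are given without stereodescriptors; the target has no stereocentre.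

**Route**

Step 1
Reactants: 1 dimethyl 3-oxopentanedioate; 2 4-(benzyloxy)benzyl chloride (2.05 equiv)
Product: 4 dimethyl 2,4-bis[4-(benzyloxy)benzyl]-3-oxopentanedioate (mixture of diastereomers), via monobenzyl keto diester 3 (not isolated)
Conditions: NaH (2 × 1.05 equiv), n-Bu4NI (cat.), THF, 0 °C → reflux; 2 added in two portions
Reagents that add atoms: none
Why: Twofold C-alkylation of a β-keto ester enolate (acetoacetic ester alkylation) should place one benzyl group on each flank, because after the first benzylation the remaining CH2 is the more acidic and less hindered site, and the iodide catalyst converts the benzylic chloride into the more reactive iodide in situ.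

Step 2
Reactants: 4 dimethyl 2,4-bis[4-(benzyloxy)benzyl]-3-oxopentanedioate
Product: 5 dimethyl 2,4-bis[4-(benzyloxy)benzyl]-3-methoxypent-2-enedioate (racemic, E/Z mixture)
Conditions: KN(SiMe3)2, 18-crown-6, THF, −78 °C; MeOTf, −78 → 0 °C
Reagents that add atoms: methyl trifluoromethanesulfonate, COS(=O)(=O)C(F)(F)F
Why: O-Alkylation of an enolate: the crown-ether-separated potassium enolate meets the hard electrophile MeOTf at oxygen, and its carbon terminus is tertiary and shielded by the benzyl group, so the enol methyl ether should form in preference to the C-methyl compound.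

Step 3
Reactants: 5 dimethyl 2,4-bis[4-(benzyloxy)benzyl]-3-methoxypent-2-enedioate
Product: 6 2,4-bis[4-(benzyloxy)benzyl]-3,5-dimethoxy-5-oxopent-3-enoic acid (racemic, E/Z mixture)
Conditions: LiOH·H2O (1.1 equiv), THF/MeOH/H2O, 0 °C → rt; then 1 M HCl, 0 °C, to pH 3
Reagents that add atoms: lithium hydroxide, [Li+].[OH-]
Why: Saponification with one equivalent of hydroxide should cleave the ester on the sp3 carbon, which is more electrophilic than the β-methoxyacrylate ester (a vinylogous carbonate); the regioisomeric half-ester, if formed, leads to the same pyrone in step 4.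

Step 4
Reactants: 6 2,4-bis[4-(benzyloxy)benzyl]-3,5-dimethoxy-5-oxopent-3-enoic acid
Product: 9 3,5-bis[4-(benzyloxy)benzyl]-4,6-dimethoxy-2H-pyran-2-one, via acid chloride 7 (not isolated), via vinylketene 8 (not isolated)
Conditions: (COCl)2, DMF (cat.), CH2Cl2, 0 °C → rt; evaporate; Et3N (2.2 equiv), PhMe, 0 °C → rt
Reagents that add atoms: none
Why: Oxalyl chloride gives acid chloride 7, Et3N removes HCl to form vinylketene 8, and the cis-disposed ester carbonyl oxygen closes onto the ketene carbon (6π oxa-electrocyclisation, the established route from glutaconic half-esters to 6-alkoxy-2-pyrones); the three-carbon (glutaconic) tautomerism of the C2–C3–C4 unit should let both alkene isomers reach the aromatic pyrone.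

Step 5
Reactants: 10 3-methoxybenzyl chloride
Product: 11 1-(but-3-yn-1-yl)-3-methoxybenzene
Conditions: HC≡CCH2MgBr [from HC≡CCH2Br, Mg, HgCl2 (cat.), Et2O, 0 °C]; then 10, Et2O/THF, 0 °C → reflux
Reagents that add atoms: propargylmagnesium bromide, C#CC[Mg]Br (made in the flask from propargyl bromide, C#CCBr)
Why: Grignard alkylation: the reagent exists as allenylmagnesium bromide and attacks the benzylic chloride through its γ-carbon (SE2′), so the but-3-ynyl product should dominate over the allene.

Step 6
Reactants: 11 1-(but-3-yn-1-yl)-3-methoxybenzene; 12 4-(benzyloxy)benzoyl chloride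
Product: 13 1-[4-(benzyloxy)phenyl]-5-(3-methoxyphenyl)pent-2-yn-1-one
Conditions: PdCl2(PPh3)2 (2 mol %), CuI (4 mol %), Et3N (1.5 equiv), THF, rt
Reagents that add atoms: none
Why: Acyl Sonogashira coupling: oxidative addition of the aroyl chloride to palladium, transmetalation from the copper acetylide and reductive elimination give the ynone at room temperature without affecting the benzyl and methyl ethers.

Step 7
Reactants: 9 3,5-bis[4-(benzyloxy)benzyl]-4,6-dimethoxy-2H-pyran-2-one; 13 1-[4-(benzyloxy)phenyl]-5-(3-methoxyphenyl)pent-2-yn-1-one (1.5 equiv)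
Product: 15 [4-(benzyloxy)phenyl]{3,5-bis[4-(benzyloxy)benzyl]-2,4-dimethoxy-6-[2-(3-methoxyphenyl)ethyl]phenyl}methanone, via bridged lactone 14 (not isolated)
Conditions: PhMe, BHT (cat.), sealed tube, 150–170 °C
Reagents that add atoms: none
Why: The electron-rich diene C3=C4–C5=C6 of pyrone 9 (a cyclic ketene acetal at C6 and an enol ether at C4, both pushing electron density to C3) adds across the electron-poor triple bond of ynone 13 in a concerted, asynchronous (4+2) cycloaddition: pyrone C3 bonds to the ynone β-carbon (future C1) and pyrone C6 to the α-carbon (future C2), giving the 2-oxabicyclo[2.2.2]octadienone 14. Cycloreversion of 14 with loss of CO2 should be fast and irreversible at this temperature, so ring A is delivered directly as the benzene. The closest known reaction type is the Diels–Alder/retro-Diels–Alder benzannulation of 6-alkoxy-2-pyrones with acetylenic ketones and esters. Ring A is closed by an intermolecular (4+2) cycloaddition that forms C6–C1 and C2–C3 in one operation, after which the lactone bridge is expelled. The two bridgehead stereocentres of 14 arise as a racemate and vanish on aromatisation, so no stereocontrol is required. The selectivity needed is regiochemical; it is secured by the matched polarisation of the partners (a Danishefsky-type 1,3-dioxygenated diene, nucleophilic at the carbon next to the lactone carbonyl, and an ynone electrophilic at its β-carbon), which places the aroyl group next to the methoxy carbon derived from pyrone C6.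

Step 8
Reactants: 15 [4-(benzyloxy)phenyl]{3,5-bis[4-(benzyloxy)benzyl]-2,4-dimethoxy-6-[2-(3-methoxyphenyl)ethyl]phenyl}methanone
Product: 16 {2-hydroxy-3,5-bis(4-hydroxybenzyl)-4-methoxy-6-[2-(3-methoxyphenyl)ethyl]phenyl}(4-hydroxyphenyl)methanone
Conditions: BCl3 (excess), C6HMe5, CH2Cl2, −78 → 0 °C; MeOH, then H2O
Reagents that add atoms: none
Why: Lewis-acid ether cleavage: BCl3 removes the three aryl benzyl ethers at low temperature (pentamethylbenzene traps the benzyl cations) and, through a six-membered boron chelate with the C2 ketone, the neighbouring C3 methyl ether, while the unchelated C5 and anisole methyl ethers should survive at or below 0 °C.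

Step 9
Reactants: 16 {2-hydroxy-3,5-bis(4-hydroxybenzyl)-4-methoxy-6-[2-(3-methoxyphenyl)ethyl]phenyl}(4-hydroxyphenyl)methanone
Product: 18 2,4,6-tris(4-hydroxybenzyl)-3-methoxy-5-[2-(3-methoxyphenyl)ethyl]phenol, via diarylmethanol 17 (not isolated)
Conditions: Et3SiH (10 equiv), CF3CO2H, CH2Cl2, 0 °C → rt
Reagents that add atoms: none
Why: Ionic hydrogenation: protonation of the diaryl ketone and hydride transfer from Et3SiH give diarylmethanol 17, which ionises in CF3CO2H to a cation stabilised by the 4-hydroxyphenyl ring and by the ortho-OH and para-OMe of ring A and takes a second hydride; the large excess of silane should keep this faster than Friedel–Crafts closure of the cation onto the anisole ring.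

**Compound list**

1 | dimethyl 3-oxopentanedioate | COC(=O)CC(=O)CC(=O)OC | starting material
2 | 4-(benzyloxy)benzyl chloride | ClCc1ccc(OCc2ccccc2)cc1 | starting material
3 | dimethyl 2-[4-(benzyloxy)benzyl]-3-oxopentanedioate (racemic) | COC(=O)CC(=O)C(Cc1ccc(OCc2ccccc2)cc1)C(=O)OC | intermediate (not isolated)
4 | dimethyl 2,4-bis[4-(benzyloxy)benzyl]-3-oxopentanedioate (mixture of diastereomers) | COC(=O)C(Cc1ccc(OCc2ccccc2)cc1)C(=O)C(Cc1ccc(OCc2ccccc2)cc1)C(=O)OC | intermediate
5 | dimethyl 2,4-bis[4-(benzyloxy)benzyl]-3-methoxypent-2-enedioate (racemic, E/Z mixture) | COC(=O)C(Cc1ccc(OCc2ccccc2)cc1)=C(OC)C(Cc1ccc(OCc2ccccc2)cc1)C(=O)OC | intermediate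
6 | 2,4-bis[4-(benzyloxy)benzyl]-3,5-dimethoxy-5-oxopent-3-enoic acid (racemic, E/Z mixture) | OC(=O)C(Cc1ccc(OCc2ccccc2)cc1)C(OC)=C(Cc1ccc(OCc2ccccc2)cc1)C(=O)OC | intermediate
7 | methyl 2,4-bis[4-(benzyloxy)benzyl]-5-chloro-3-methoxy-5-oxopent-2-enoate (acid chloride) | ClC(=O)C(Cc1ccc(OCc2ccccc2)cc1)C(OC)=C(Cc1ccc(OCc2ccccc2)cc1)C(=O)OC | intermediate (not isolated)
8 | methyl 2,4-bis[4-(benzyloxy)benzyl]-3-methoxy-5-oxopenta-2,4-dienoate (vinylketene) | O=C=C(Cc1ccc(OCc2ccccc2)cc1)C(OC)=C(Cc1ccc(OCc2ccccc2)cc1)C(=O)OC | intermediate (not isolated)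
9 | 3,5-bis[4-(benzyloxy)benzyl]-4,6-dimethoxy-2H-pyran-2-one | O=c1oc(OC)c(Cc2ccc(OCc3ccccc3)cc2)c(OC)c1Cc1ccc(OCc2ccccc2)cc1 | intermediate
10 | 3-methoxybenzyl chloride | COc1cccc(CCl)c1 | starting material
11 | 1-(but-3-yn-1-yl)-3-methoxybenzene | COc1cccc(CCC#C)c1 | intermediate
12 | 4-(benzyloxy)benzoyl chloride | O=C(Cl)c1ccc(OCc2ccccc2)cc1 | starting material
13 | 1-[4-(benzyloxy)phenyl]-5-(3-methoxyphenyl)pent-2-yn-1-one | COc1cccc(CCC#CC(=O)c2ccc(OCc3ccccc3)cc2)c1 | intermediate
14 | 7-[4-(benzyloxy)benzoyl]-4,6-bis[4-(benzyloxy)benzyl]-1,5-dimethoxy-8-[2-(3-methoxyphenyl)ethyl]-2-oxabicyclo[2.2.2]octa-5,7-dien-3-one (racemic) | O=C1OC2(OC)C(Cc3ccc(OCc4ccccc4)cc3)=C(OC)C1(Cc5ccc(OCc6ccccc6)cc5)C(CCc7cccc(OC)c7)=C2C(=O)c8ccc(OCc9ccccc9)cc8 | intermediate (not isolated)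
15 | [4-(benzyloxy)phenyl]{3,5-bis[4-(benzyloxy)benzyl]-2,4-dimethoxy-6-[2-(3-methoxyphenyl)ethyl]phenyl}methanone | COc1cccc(CCc2c(C(=O)c3ccc(OCc4ccccc4)cc3)c(OC)c(Cc3ccc(OCc4ccccc4)cc3)c(OC)c2Cc2ccc(OCc3ccccc3)cc2)c1 | intermediate
16 | {2-hydroxy-3,5-bis(4-hydroxybenzyl)-4-methoxy-6-[2-(3-methoxyphenyl)ethyl]phenyl}(4-hydroxyphenyl)methanone | COc1cccc(CCc2c(C(=O)c3ccc(O)cc3)c(O)c(Cc3ccc(O)cc3)c(OC)c2Cc2ccc(O)cc2)c1 | intermediate
17 | 2-[hydroxy(4-hydroxyphenyl)methyl]-4,6-bis(4-hydroxybenzyl)-5-methoxy-3-[2-(3-methoxyphenyl)ethyl]phenol (racemic) | COc1cccc(CCc2c(C(O)c3ccc(O)cc3)c(O)c(Cc3ccc(O)cc3)c(OC)c2Cc2ccc(O)cc2)c1 | intermediate (not isolated)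
18 | 2,4,6-tris(4-hydroxybenzyl)-3-methoxy-5-[2-(3-methoxyphenyl)ethyl]phenol | COc1cccc(CCc2c(Cc3ccc(O)cc3)c(O)c(Cc3ccc(O)cc3)c(OC)c2Cc2ccc(O)cc2)c1 | target

**Step count**

Total steps: 9. Longest linear sequence: 7 steps (steps 1, 2, 3, 4, 7, 8, 9); steps 5 and 6 form the ynone branch.

**Steps most likely to fail**

Step 7 (key step). Bond formation at the two fully substituted diene termini may be too slow, so that the ynone isomerises or oligomerises and the pyrone decays before the adduct forms. The fallback keeps the same disconnection but uses a smaller, more electrophilic dienophile; it sets out from alkyne 11 and comes back at ketone 15. Lithiation of 11 (n-BuLi, THF, −78 °C) and quenching with DMF should give 5-(3-methoxyphenyl)pent-2-ynal F1. Heated with pyrone 9 in PhMe, F1 should add with the same orientation to give the bridged lactone aldehyde F2, which loses CO2 to 3,5-bis[4-(benzyloxy)benzyl]-2,4-dimethoxy-6-[2-(3-methoxyphenyl)ethyl]benzaldehyde F3. Addition of 4-(benzyloxy)phenylmagnesium bromide (THF, 0 °C) should give the diarylmethanol F4, and Dess–Martin oxidation (CH2Cl2, rt) returns ketone 15.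

Step 4. Ring closure may stall if the alkene isomers do not interconvert, and the acylated ketene-acetal character of the pyrone may lead to hydrolytic ring opening during isolation. The fallback closes the ring first and methylates afterwards; it sets out from diester 5 and comes back at pyrone 9. Saponification of both esters (KOH, MeOH/H2O, reflux; cold dilute acid) should give 2,4-bis[4-(benzyloxy)benzyl]-3-methoxypent-2-enedioic acid F5. Ac2O (60 °C) should close it, with the double-bond mobility typical of glutaconic acids, to the cyclic anhydride, which exists as 3,5-bis[4-(benzyloxy)benzyl]-6-hydroxy-4-methoxy-2H-pyran-2-one F6. Its anion is symmetrical about the methoxy carbon, so O-methylation with Me3SiCHN2 (PhMe/MeOH, 0 °C) at either carbonyl oxygen gives 9.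

Step 8. Over-cleavage may occur: loss of the C5 methyl ether (twisted out of conjugation by its two benzyl neighbours) or of the anisole methyl ether, or C-benzylation of the electron-rich rings by untrapped benzyl cations. The fallback separates the two deprotections; it sets out from ketone 15 and comes back at ketone 16. MgI2·OEt2 (PhMe, 80 °C) should cleave only the methyl ether that can chelate magnesium with the C2 ketone, giving {3,5-bis[4-(benzyloxy)benzyl]-2-hydroxy-4-methoxy-6-[2-(3-methoxyphenyl)ethyl]phenyl}[4-(benzyloxy)phenyl]methanone F7. Hydrogenolysis (H2, Pd/C, EtOAc/MeOH, rt) then removes the three benzyl ethers under neutral conditions that leave methyl ethers untouched and gives 16.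

**Further compounds**

F1 | step 7 | 5-(3-methoxyphenyl)pent-2-ynal | COc1cccc(CCC#CC=O)c1
F2 | step 7 | bridged lactone aldehyde, 4,6-bis[4-(benzyloxy)benzyl]-1,5-dimethoxy-8-[2-(3-methoxyphenyl)ethyl]-3-oxo-2-oxabicyclo[2.2.2]octa-5,7-diene-7-carbaldehyde (racemic) | O=C1OC2(OC)C(Cc3ccc(OCc4ccccc4)cc3)=C(OC)C1(Cc5ccc(OCc6ccccc6)cc5)C(CCc7cccc(OC)c7)=C2C=O
F3 | step 7 | 3,5-bis[4-(benzyloxy)benzyl]-2,4-dimethoxy-6-[2-(3-methoxyphenyl)ethyl]benzaldehyde | COc1cccc(CCc2c(C=O)c(OC)c(Cc3ccc(OCc4ccccc4)cc3)c(OC)c2Cc2ccc(OCc3ccccc3)cc2)c1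
F4 | step 7 | diarylmethanol, [4-(benzyloxy)phenyl]{3,5-bis[4-(benzyloxy)benzyl]-2,4-dimethoxy-6-[2-(3-methoxyphenyl)ethyl]phenyl}methanol (racemic) | COc1cccc(CCc2c(C(O)c3ccc(OCc4ccccc4)cc3)c(OC)c(Cc3ccc(OCc4ccccc4)cc3)c(OC)c2Cc2ccc(OCc3ccccc3)cc2)c1
F5 | step 4 | 2,4-bis[4-(benzyloxy)benzyl]-3-methoxypent-2-enedioic acid | OC(=O)C(Cc1ccc(OCc2ccccc2)cc1)=C(OC)C(Cc1ccc(OCc2ccccc2)cc1)C(=O)O
F6 | step 4 | 3,5-bis[4-(benzyloxy)benzyl]-6-hydroxy-4-methoxy-2H-pyran-2-one | O=c1oc(O)c(Cc2ccc(OCc3ccccc3)cc2)c(OC)c1Cc1ccc(OCc2ccccc2)cc1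
F7 | step 8 | {3,5-bis[4-(benzyloxy)benzyl]-2-hydroxy-4-methoxy-6-[2-(3-methoxyphenyl)ethyl]phenyl}[4-(benzyloxy)phenyl]methanone | COc1cccc(CCc2c(C(=O)c3ccc(OCc4ccccc4)cc3)c(O)c(Cc3ccc(OCc4ccccc4)cc3)c(OC)c2Cc2ccc(OCc3ccccc3)cc2)c1
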